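A small charge of free catalyst, 0.5 mol% on the starting material, works in the dawn flask, so its turnovers can be counted.

| setting | dawn | noon | flask |
|---|---|---|---|
| starting material | 0.050 M | 0.050 M | 0.050 M |
| second substrate | 2 equiv | 2 equiv | 2.00 equiv |
| free catalyst | 0.5 mol% | 0.5 mol% | 0.5 mol% |
| temperature | 25 °C | 10 °C | 25 °C |
| remark | the very flask that is asked about, followed so far | run made earlier |  |
| time |  |  | 8.0 h |

- dawn (time / min: target / %, starting material / %): 25.0: 43.9, 47.7; 80.0: 44.0, 47.4; 120: 44.2, 47.6; 180: 43.3, 47.3; 300: 43.5, 47.0
- noon (time / min: target / %, starting material / %): 50.0: 54.5, 32.3; 180: 56.2, 27.5; 240: 56.4, 27.2; 360: 56.0, 26.8; 600: 56.4, 27.3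

(standard deviation of a reading: 0.3 percentage points)

- amber: at 8.0 h add free catalyst, 50.0% of the amount charged, then wait 2.5 h
- blue: at 8.0 h take out 90% of the target then present, then wait 2.5 h
- teal: at 8.0 h raise the temperature by 25 K, then wait 2.5 h
- ochre: change nothing and wait 2.5 h more

- target taken out counts as made
- additions bring no volume worth counting

- target, in percent of the starting material first charged, at 8.0 h
- the option that brings most further target ("none" if no option brings more than 2 percentage points) (amber / blue / teal / ochre / none)
- target present, with what was taken out counted in, in percent of the starting material first charged, after teal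
- target present, with what was taken out counted in, in percent of the starting material first charged, after ochre

Has the dawn flask stopped? Its five readings average 47.4% starting material and 43.8% target, and they are flat from 25.0 min to 300 min. So the reckoning here puts target at that reading at 8.0 h, and waiting looks useless.

How much has each catalyst done? Let N = 105, the starting material used up per free catalyst charged, the turnover number. The colder noon run stopped at N = 146, more than the dawn flask.

Is the catalyst dead, or is the mixture balanced? The noon run's missing share grows from 13.2% at 50.0 min to 16.3% at 180 min, then stands still with the target. That reads as a stopped catalyst, though the readings don't exclude a balance. The reckoning here takes a dead catalyst. Then amber's added catalyst, at N, uses 26.3% of the starting material charged. At the dawn flask's share of target in what was used, that is 22 percentage points of target, against a margin of 2 points. On this reckoning teal, blue and ochre bring no further target, so the reckoning here picks amber.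

The forecast gives 43.8% now, 43.8% after ochre and 21% after teal, and it picks blue: “Extra catalyst does nothing and waiting does nothing. Removing target pulls the equilibrium forward, so blue wins.” The two part here.

The flask gives 44.0% now, 44.0% after ochre and 44.0% after teal. Blue brings 0 points, and amber brings 8.9 points, so the best option is amber.

    second substrate + free catalyst ⇌ catalyst intermediate B (K = 9.50 M⁻¹, k = 54.0 M⁻¹ s⁻¹, Ea = 39.0 kJ mol⁻¹, ΔH = −90.0 kJ mol⁻¹)
    starting material + free catalyst ⇌ catalyst intermediate A (K = 53.0 M⁻¹, k = 41.0 M⁻¹ s⁻¹, Ea = 38.0 kJ mol⁻¹, ΔH = −63.0 kJ mol⁻¹)
    second substrate + free catalyst → spent catalyst (k = 0.130 M⁻¹ s⁻¹, Ea = 46.0 kJ mol⁻¹)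
    catalyst intermediate A → free catalyst + target (k = 3.40 s⁻¹, Ea = 67.0 kJ mol⁻¹)
    target + free catalyst ⇌ isomer of the product + free catalyst, rate k5*[free catalyst]*[target] forward; the back reaction follows from the equilibrium constant (K = 1.40, k = 16.0 M⁻¹ s⁻¹, Ea = 46.0 kJ mol⁻¹, ΔH = −15.0 kJ mol⁻¹)
    catalyst intermediate B → free catalyst + second product (k = 1.90 s⁻¹, Ea = 77.0 kJ mol⁻¹)
    (constants at 25 °C)

At 480 min the flask holds spent catalyst at 100% and free catalyst at 0%. By each forward step alone, the other concentrations held at their charge, second substrate has a half-life of 0.86 min toward catalyst intermediate B and 5.9 h toward spent catalyst, a ratio of 412. Amber's target gain was priced by N at 22 points and came to 8.9 points. A neighbour charged with 0.2 mol% of free catalyst is put by N at 21.0% of starting material used; it keeps 76.2%, so 23.8% went.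

The numbers in the tables stem from a simulated flask on assumed constants, and the scatter is random.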